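The route rests on closing the cyclopentene ring at the C1–C2 bond, which joins the ring CH carrying the CH2–dione arm to the ring alkene carbon carrying the (Z)-dienyl chain. A cationic gold-catalysed 5-endo-dig carbocyclisation of a methyl enol ether onto an enyne forms this bond, the ring alkene, the C1 stereocentre (directed by the adjacent silyloxy-bearing quaternary carbon C5) and the aldehyde at C1 in one operation. The step exploits the 1,5-relationship of C1 and C2 through C5, C4 and C3 of the five-membered ring. Its precursor is an acyclic (S)-3-silyloxy-1,5-enyne built from (R)-2-methylglycidol, acetylide, a methoxymethylene ylide and a (Z)-alkenyl iodide. Reductive alkylation of (S)-4-methoxycyclohexane-1,3-dione with the aldehyde then joins the halves.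

Key step: step 13

Remark: the target is written as one enol tautomer of a 2-alkyl-4-methoxycyclohexane-1,3-dione, and the tautomers interconvert; enol ethers 17 and 18 are carried on as E/Z mixtures at the enol ether double bond, which disappears in step 13.

Step 1
Reactants: 1 but-2-yn-1-ol
Product: 3 (Z)-3-iodobut-2-en-1-ol, via cyclic sodium alkenylalanate 2 (not isolated)
Conditions: NaAlH2(OCH2CH2OMe)2 (Red-Al), THF, 0 °C → rt; then I2, THF, −78 → 0 °C
Reagents that add atoms: iodine, [I][I]
Why: Hydroxyl-directed trans-hydroalumination of the propargylic alcohol places aluminium at C3 anti to the delivered hydride, and iodinolysis of the C–Al bond with retention should give the Z-alkenyl iodide (iodine cis to CH2OH).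

Step 2
Reactants: 3 (Z)-3-iodobut-2-en-1-ol
Product: 4 (Z)-1-bromo-3-iodobut-2-ene
Conditions: CBr4, PPh3, CH2Cl2, 0 °C
Reagents that add atoms: carbon tetrabromide, BrC(Br)(Br)Br
Why: Appel bromination converts the primary allylic alcohol into the bromide under neutral conditions without touching the alkenyl iodide or the alkene geometry.

Step 3
Reactants: 4 (Z)-1-bromo-3-iodobut-2-ene
Product: 5 (Z)-2-iodo-6-methylhepta-2,5-diene
Conditions: (CH3)2C=CHMgBr, CuI (10 mol %), THF, −30 → 0 °C
Reagents that add atoms: 2-methylprop-1-enylmagnesium bromide, CC(C)=C[Mg]Br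
Why: Copper-catalysed coupling of an alkenyl Grignard reagent with a primary allylic bromide should proceed by direct SN2 substitution because the γ-carbon is fully substituted and bears iodine, while the alkenyl iodide is inert to the alkenylmagnesium reagent at low temperature, so the Z geometry is kept and the skipped diene results.

Step 4
Reactants: 6 methyl (S)-oxirane-2-carboxylate (methyl (S)-glycidate)
Product: 7 methyl (S)-2-hydroxy-5-methylhex-5-enoate
Conditions: CH2=C(CH3)CH2MgCl (2 equiv), CuBr·SMe2 (1 equiv), THF, −78 → −40 °C; aq. NH4Cl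
Reagents that add atoms: (2-methylallyl)magnesium chloride, C=C(C)C[Mg]Cl
Why: Organocuprate opening of a glycidic ester occurs at the unsubstituted C3 by SN2 attack and spares both the ester and the C2–O bond, so the (S) configuration of the epoxide is carried unchanged into the α-hydroxy ester.

Step 5
Reactants: 7 methyl (S)-2-hydroxy-5-methylhex-5-enoate
Product: 8 methyl (S)-2-methoxy-5-methylhex-5-enoate
Conditions: MeI, Ag2O, MeCN, rt, dark
Reagents that add atoms: iodomethane, [CH3]I
Why: Ag2O-promoted O-methylation (Williamson-type, non-basic) etherifies the α-hydroxy ester without enolisation of the adjacent ester, so the stereocentre should be preserved.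

Step 6
Reactants: 8 methyl (S)-2-methoxy-5-methylhex-5-enoate
Product: 10 methyl (S)-2-methoxy-5-oxohexanoate, via secondary ozonide 9 (not isolated)
Conditions: O3, CH2Cl2, −78 °C; then Me2S, −78 °C → rt
Reagents that add atoms: ozone, [O-][O+]=O
Why: Ozonolysis of the 1,1-disubstituted alkene with reductive work-up excises the methylene carbon and leaves the methyl ketone, while ether, ester and stereocentre are inert.

Step 7
Reactants: 10 methyl (S)-2-methoxy-5-oxohexanoate
Product: 11 (S)-4-methoxycyclohexane-1,3-dione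
Conditions: LiN(SiMe3)2 (2.2 equiv), THF, −78 → 0 °C; aq. HCl
Reagents that add atoms: none
Why: Kinetic deprotonation of the methyl ketone followed by intramolecular Claisen (Dieckmann-type) condensation onto the activated α-methoxy ester closes the six-membered 1,3-dione, which is trapped at once as its stable enolate; the ester α-hydrogen is several pK units less acidic than the ketone hydrogens, so the stereocentre should survive.

Step 8
Reactants: 12 (R)-2-methylglycidol
Product: 13 (S)-2-methylpent-4-yne-1,2-diol
Conditions: LiC≡CH·H2NCH2CH2NH2 (3 equiv), DMSO, 0 °C → rt; aq. NH4Cl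
Reagents that add atoms: lithium acetylide ethylenediamine complex, [Li+].[C-]#C.NCCN
Why: SN2 opening of the 2,2-disubstituted epoxide by acetylide at the primary carbon leaves the quaternary stereocentre untouched (its C–O bond is not broken) and gives the tertiary homopropargylic alcohol as the (S)-diol.

Step 9
Reactants: 13 (S)-2-methylpent-4-yne-1,2-diol
Product: 14 (S)-4-methyl-4,5-bis(triethylsilyloxy)pent-1-yne
Conditions: Et3SiOTf, 2,6-lutidine, CH2Cl2, −78 → 0 °C
Reagents that add atoms: triethylsilyl trifluoromethanesulfonate, CC[Si](CC)(CC)OS(=O)(=O)C(F)(F)F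
Why: The silyl triflate with a hindered pyridine base silylates both the primary and the tertiary hydroxyl group, and the tertiary triethylsilyl ether later blocks O-attack on the gold-activated alkyne.

Step 10
Reactants: 14 (S)-4-methyl-4,5-bis(triethylsilyloxy)pent-1-yne
Product: 16 (S)-2-methyl-2-(triethylsilyloxy)pent-4-ynal, via alkoxysulfonium chloride 15 (not isolated)
Conditions: (COCl)2, DMSO, CH2Cl2, −78 → −40 °C; then Et3N, −78 → 0 °C
Reagents that add atoms: none
Why: Swern oxidation of a primary triethylsilyl ether proceeds directly to the aldehyde because the activated sulfonium reagent cleaves only the unhindered primary Si–O bond, while the tertiary silyl ether is inert and the α-quaternary aldehyde cannot epimerise.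

Step 11
Reactants: 16 (S)-2-methyl-2-(triethylsilyloxy)pent-4-ynal
Product: 17 (S)-1-methoxy-3-methyl-3-(triethylsilyloxy)hex-1-en-5-yne (E/Z mixture)
Conditions: Ph3P(CH2OMe)Cl, KN(SiMe3)2, THF, 0 °C; then 16, −78 °C → rt
Reagents that add atoms: (methoxymethyl)triphenylphosphonium chloride, COC[P+](c1ccccc1)(c1ccccc1)c1ccccc1.[Cl-]
Why: Wittig methoxymethylenation of the non-enolisable aldehyde installs the enol ether (E/Z mixture, both isomers used) that serves as the carbon nucleophile of the key step.

Step 12
Reactants: 17 (S)-1-methoxy-3-methyl-3-(triethylsilyloxy)hex-1-en-5-yne; 5 (Z)-2-iodo-6-methylhepta-2,5-diene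
Product: 18 (3S,7Z)-1-methoxy-3,7,11-trimethyl-3-(triethylsilyloxy)dodeca-1,7,10-trien-5-yne
Conditions: Pd(PPh3)2Cl2 (3 mol %), CuI (6 mol %), Et3N, THF (degassed), rt
Reagents that add atoms: none
Why: Sonogashira coupling joins the terminal alkyne to the alkenyl iodide with retention of the Z geometry under basic conditions that the enol ether and the silyl ether tolerate.

Step 13
Reactants: 18 (3S,7Z)-1-methoxy-3,7,11-trimethyl-3-(triethylsilyloxy)dodeca-1,7,10-trien-5-yne
Product: 19 (1R,5S)-5-methyl-2-[(Z)-6-methylhepta-2,5-dien-2-yl]-5-(triethylsilyloxy)cyclopent-2-ene-1-carbaldehyde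
Conditions: Ph3PAuCl (5 mol %), AgSbF6 (5 mol %), 2,6-di-tert-butyl-4-methylpyridine (10 mol %), CH2Cl2/H2O, rt
Reagents that add atoms: water, O
Why: Ph3PAu+ coordinates the alkyne, the enol ether carbon C2 of 18 attacks alkyne carbon C6 anti to gold, water captures the resulting oxocarbenium ion (loss of methanol gives the aldehyde) and protodeauration of the alkenylgold installs the ring C–H, so the new C–C bond, the endocyclic alkene and the aldehyde arise together. The closest known reaction type is the gold-catalysed 5-endo-dig carbocyclisation of silyl and alkyl enol ethers onto alkynes (Conia-ene-type, related to the 5-endo alkoxycyclisation of 1,5-enynes). The cyclopentene closes in the 5-endo-dig mode, with both alkyne carbons ending in the ring. The new stereocentre is controlled by the adjacent quaternary carbon: with the ring CH2 held perpendicular to the enol ether plane, the smaller silyloxy oxygen should sit next to the enol double bond and the methyl group next to the vinylic hydrogen (minimised allylic strain), which places the formyl group cis to the silyloxy group and trans to methyl, also the less crowded product. The step needs attack by the enol ether and not by the trisubstituted prenyl alkene, and no ionisation of the allylic silyl ether; the much higher nucleophilicity of the enol ether, the 1,5-spacing and the buffered medium should secure this.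

Step 14
Reactants: 19 (1R,5S)-5-methyl-2-[(Z)-6-methylhepta-2,5-dien-2-yl]-5-(triethylsilyloxy)cyclopent-2-ene-1-carbaldehyde; 11 (S)-4-methoxycyclohexane-1,3-dione
Product: 21 (S)-3-hydroxy-4-methoxy-2-{[(1R,5S)-5-methyl-2-[(Z)-6-methylhepta-2,5-dien-2-yl]-5-(triethylsilyloxy)cyclopent-2-en-1-yl]methyl}cyclohex-2-en-1-one, via alkylidene dione 20 (not isolated)
Conditions: Hantzsch ester (diethyl 2,6-dimethyl-1,4-dihydropyridine-3,5-dicarboxylate), L-proline (10 mol %), CH2Cl2, rt
Reagents that add atoms: none
Why: Three-component reductive alkylation, in which Knoevenagel condensation of the aldehyde at C2 of the 1,3-dione (the only doubly activated carbon) is followed by in situ conjugate transfer hydrogenation of the alkylidene dione by the Hantzsch ester, forms the CH2 link under nearly neutral conditions that should leave the adjacent stereocentre, the silyl ether and the dienes untouched.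

Step 15
Reactants: 21 (S)-3-hydroxy-4-methoxy-2-{[(1R,5S)-5-methyl-2-[(Z)-6-methylhepta-2,5-dien-2-yl]-5-(triethylsilyloxy)cyclopent-2-en-1-yl]methyl}cyclohex-2-en-1-one
Product: 22 (S)-3-hydroxy-2-{[(1R,5S)-5-hydroxy-5-methyl-2-[(Z)-6-methylhepta-2,5-dien-2-yl]cyclopent-2-en-1-yl]methyl}-4-methoxycyclohex-2-en-1-one
Conditions: HF·pyridine, pyridine, THF, 0 °C → rt
Reagents that add atoms: none
Why: Fluoride-mediated cleavage of the tertiary triethylsilyl ether under buffered conditions liberates the tertiary alcohol without dehydration and without epimerisation of the enolised dione.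

Compound list
1 | but-2-yn-1-ol | CC#CCO | starting material
2 | sodium 2,2-bis(2-methoxyethoxy)-3-methyl-2,5-dihydro-1,2-oxaluminol-2-uide (cyclic alkenylalanate, not isolated) | CC1=CCO[Al-]1(OCCOC)OCCOC.[Na+] | intermediate
3 | (Z)-3-iodobut-2-en-1-ol | I/C(C)=C\CO | intermediate
4 | (Z)-1-bromo-3-iodobut-2-ene | I/C(C)=C\CBr | intermediate
5 | (Z)-2-iodo-6-methylhepta-2,5-diene | I/C(C)=C\CC=C(C)C | intermediate
6 | methyl (S)-oxirane-2-carboxylate | COC(=O)[C@@H]1CO1 | starting material
7 | methyl (S)-2-hydroxy-5-methylhex-5-enoate | C=C(C)CC[C@H](O)C(=O)OC | intermediate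
8 | methyl (S)-2-methoxy-5-methylhex-5-enoate | C=C(C)CC[C@H](OC)C(=O)OC | intermediate
9 | methyl (2S)-2-methoxy-4-(3-methyl-1,2,4-trioxolan-3-yl)butanoate (secondary ozonide, not isolated) | CC1(CC[C@H](OC)C(=O)OC)OCOO1 | intermediate
10 | methyl (S)-2-methoxy-5-oxohexanoate | CC(=O)CC[C@H](OC)C(=O)OC | intermediate
11 | (S)-4-methoxycyclohexane-1,3-dione | CO[C@H]1CCC(=O)CC1=O | intermediate
12 | (R)-2-methylglycidol | C[C@]1(CO1)CO | starting material
13 | (S)-2-methylpent-4-yne-1,2-diol | C#CC[C@](C)(O)CO | intermediate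
14 | (S)-4-methyl-4,5-bis(triethylsilyloxy)pent-1-yne | C#CC[C@](C)(O[Si](CC)(CC)CC)CO[Si](CC)(CC)CC | intermediate
15 | dimethyl{[(2S)-2-methyl-2-(triethylsilyloxy)pent-4-yn-1-yl]oxy}sulfonium chloride (not isolated) | C#CC[C@](C)(O[Si](CC)(CC)CC)CO[S+](C)C.[Cl-] | intermediate
16 | (S)-2-methyl-2-(triethylsilyloxy)pent-4-ynal | C#CC[C@](C)(O[Si](CC)(CC)CC)C=O | intermediate
17 | (S)-1-methoxy-3-methyl-3-(triethylsilyloxy)hex-1-en-5-yne (E/Z mixture at C1=C2) | COC=C[C@@](C)(O[Si](CC)(CC)CC)CC#C | intermediate
18 | (3S,7Z)-1-methoxy-3,7,11-trimethyl-3-(triethylsilyloxy)dodeca-1,7,10-trien-5-yne (E/Z mixture at C1=C2) | COC=C[C@@](C)(O[Si](CC)(CC)CC)CC#C/C(C)=C\CC=C(C)C | intermediate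
19 | (1R,5S)-5-methyl-2-[(Z)-6-methylhepta-2,5-dien-2-yl]-5-(triethylsilyloxy)cyclopent-2-ene-1-carbaldehyde | O=C[C@@H]1C(/C(C)=C\CC=C(C)C)=CC[C@]1(C)O[Si](CC)(CC)CC | intermediate
20 | (4S)-4-methoxy-2-{[(1R,5S)-5-methyl-2-[(Z)-6-methylhepta-2,5-dien-2-yl]-5-(triethylsilyloxy)cyclopent-2-en-1-yl]methylidene}cyclohexane-1,3-dione (not isolated) | CO[C@H]1CCC(=O)C(=C[C@@H]2C(/C(C)=C\CC=C(C)C)=CC[C@]2(C)O[Si](CC)(CC)CC)C1=O | intermediate
21 | (S)-3-hydroxy-4-methoxy-2-{[(1R,5S)-5-methyl-2-[(Z)-6-methylhepta-2,5-dien-2-yl]-5-(triethylsilyloxy)cyclopent-2-en-1-yl]methyl}cyclohex-2-en-1-one | CO[C@H]1CCC(=O)C(C[C@@H]2C(/C(C)=C\CC=C(C)C)=CC[C@]2(C)O[Si](CC)(CC)CC)=C1O | intermediate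
22 | (S)-3-hydroxy-2-{[(1R,5S)-5-hydroxy-5-methyl-2-[(Z)-6-methylhepta-2,5-dien-2-yl]cyclopent-2-en-1-yl]methyl}-4-methoxycyclohex-2-en-1-one | CO[C@H]1CCC(=O)C(C[C@@H]2C(/C(C)=C\CC=C(C)C)=CC[C@]2(C)O)=C1O | target

Total step count: 15 steps.
Longest linear sequence: 8 steps (steps 8 to 15, from 12 to 22).

Steps most likely to fail

Step 13. The gold-activated enyne may be intercepted by the prenyl alkene of the cis-disposed dienyl chain, the allylic silyloxy enol ether may ionise or hydrolyse before it cyclises, or the two faces of the enol ether may be poorly differentiated. The fallback sets out from 17 and closes the ring before the side chain is present. Deprotonation and iodination (n-BuLi, THF, −78 °C; I2) would give the iodoalkyne (S)-6-iodo-1-methoxy-3-methyl-3-(triethylsilyloxy)hex-1-en-5-yne F1. Gold-catalysed cyclisation of this simple haloalkyne (Ph3PAuCl, AgSbF6, CH2Cl2/H2O) should give the alkenyl iodide (1R,5S)-2-iodo-5-methyl-5-(triethylsilyloxy)cyclopent-2-ene-1-carbaldehyde F2, from which an unwanted diastereomer, if formed, can be separated. Negishi coupling (Pd(PPh3)4, THF, rt) with (Z)-(6-methylhepta-2,5-dien-2-yl)zinc chloride F3, made from 5 by iodine–lithium exchange (t-BuLi, Et2O, −78 °C) and ZnCl2, comes back to the route at 19.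

Step 14. The α-stereocentre of 19 may epimerise through enamine or dienol formation, the Knoevenagel adduct may lose silanol by vinylogous β-elimination, or a second dione may add to the adduct. The fallback sets out from 19 and from 11 and joins them by cross-coupling, with no carbonyl group at the linking carbon. Reduction of 19 (NaBH4, MeOH, 0 °C) would give [(1S,5S)-5-methyl-2-[(Z)-6-methylhepta-2,5-dien-2-yl]-5-(triethylsilyloxy)cyclopent-2-en-1-yl]methanol F4. Iodination (I2, PPh3, imidazole, CH2Cl2) gives (1R,5S)-1-(iodomethyl)-5-methyl-2-[(Z)-6-methylhepta-2,5-dien-2-yl]-5-(triethylsilyloxy)cyclopent-2-ene F5, and zinc insertion (Zn dust, LiCl, THF) gives {[(1R,5S)-5-methyl-2-[(Z)-6-methylhepta-2,5-dien-2-yl]-5-(triethylsilyloxy)cyclopent-2-en-1-yl]methyl}zinc iodide F6. In parallel, 11 is O-methylated (Me3SiCHN2, MeOH) to the vinylogous ester (S)-3,6-dimethoxycyclohex-2-en-1-one F7 (a regioisomeric enol ether would converge at the final hydrolysis) and iodinated (I2, pyridine, CH2Cl2) to (S)-2-iodo-3,6-dimethoxycyclohex-2-en-1-one F8. Negishi coupling of F6 with F8 (Pd(OAc)2, 2-dicyclohexylphosphino-2′,6′-dimethoxybiphenyl, THF) should give (S)-3,6-dimethoxy-2-{[(1R,5S)-5-methyl-2-[(Z)-6-methylhepta-2,5-dien-2-yl]-5-(triethylsilyloxy)cyclopent-2-en-1-yl]methyl}cyclohex-2-en-1-one F9. Aqueous HCl in THF then cleaves the enol ether and the silyl ether in one operation and comes back to the route at 22.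

Step 7. The strong base may enolise the α-methoxy ester and erode the enantiomeric purity, or intermolecular condensation may compete with ring closure. The fallback sets out from 10 and closes the ring by soft enolisation instead of a strong amide base. Saponification (LiOH, THF/H2O, 0 °C) gives (S)-2-methoxy-5-oxohexanoic acid F10, which is activated as pentafluorophenyl (S)-2-methoxy-5-oxohexanoate F11 (C6F5OH, EDC·HCl, CH2Cl2). Soft enolisation of the ketone (MgBr2·OEt2, i-Pr2NEt, CH2Cl2, rt) and intramolecular C-acylation under these weakly basic conditions come back to the route at 11.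

Further compounds
F1 | step 13 | (S)-6-iodo-1-methoxy-3-methyl-3-(triethylsilyloxy)hex-1-en-5-yne | COC=C[C@@](C)(O[Si](CC)(CC)CC)CC#CI
F2 | step 13 | (1R,5S)-2-iodo-5-methyl-5-(triethylsilyloxy)cyclopent-2-ene-1-carbaldehyde | O=C[C@@H]1C(I)=CC[C@]1(C)O[Si](CC)(CC)CC
F3 | step 13 | (Z)-(6-methylhepta-2,5-dien-2-yl)zinc chloride | Cl[Zn]/C(C)=C\CC=C(C)C
F4 | step 14 | [(1S,5S)-5-methyl-2-[(Z)-6-methylhepta-2,5-dien-2-yl]-5-(triethylsilyloxy)cyclopent-2-en-1-yl]methanol | OC[C@@H]1C(/C(C)=C\CC=C(C)C)=CC[C@]1(C)O[Si](CC)(CC)CC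
F5 | step 14 | (1R,5S)-1-(iodomethyl)-5-methyl-2-[(Z)-6-methylhepta-2,5-dien-2-yl]-5-(triethylsilyloxy)cyclopent-2-ene | IC[C@@H]1C(/C(C)=C\CC=C(C)C)=CC[C@]1(C)O[Si](CC)(CC)CC
F6 | step 14 | {[(1R,5S)-5-methyl-2-[(Z)-6-methylhepta-2,5-dien-2-yl]-5-(triethylsilyloxy)cyclopent-2-en-1-yl]methyl}zinc iodide | I[Zn]C[C@@H]1C(/C(C)=C\CC=C(C)C)=CC[C@]1(C)O[Si](CC)(CC)CC
F7 | step 14 | (S)-3,6-dimethoxycyclohex-2-en-1-one | CO[C@H]1CCC(OC)=CC1=O
F8 | step 14 | (S)-2-iodo-3,6-dimethoxycyclohex-2-en-1-one | CO[C@H]1CCC(OC)=C(I)C1=O
F9 | step 14 | (S)-3,6-dimethoxy-2-{[(1R,5S)-5-methyl-2-[(Z)-6-methylhepta-2,5-dien-2-yl]-5-(triethylsilyloxy)cyclopent-2-en-1-yl]methyl}cyclohex-2-en-1-one | CO[C@H]1CCC(OC)=C(C[C@@H]2C(/C(C)=C\CC=C(C)C)=CC[C@]2(C)O[Si](CC)(CC)CC)C1=O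
F10 | step 7 | (S)-2-methoxy-5-oxohexanoic acid | CC(=O)CC[C@H](OC)C(=O)O
F11 | step 7 | pentafluorophenyl (S)-2-methoxy-5-oxohexanoate | CC(=O)CC[C@H](OC)C(=O)Oc1c(F)c(F)c(F)c(F)c1F
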